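The earlier runs and the new flask are simulated for an exercise; scatter was added.

- In a one-step world each starting complex takes one incoming ligand, so the flask stops when the incoming ligand is gone.

| flask | starting complex | incoming ligand | scavenger | capture agent | remark | time |
|---|---|---|---|---|---|---|
| theta | 0.042 M | 0.0315 M | 0.0756 M | 0.063 M | run made earlier |  |
| dawn | 0.063 M | 0.0315 M | 0.0760 M | 0.0630 M |  | 2.0 h |
| midnight | 0.063 M | 0.0315 M | 0.150 M | 0.0630 M |  | 2.0 h |

theta run (percent of the starting complex charged)

| time / min | starting complex / % | complex with two exchanged / % |
|---|---|---|
| 6.00 | 92.6 | 0 |
| 12.0 | 86.7 | 1.3 |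
| 30.0 | 79.1 | 1.8 |
| 80.0 | 58.6 | 2.0 |

(readings scatter by 1 percentage point)

- the numbers in the tables scatter by 1 percentage point (one standard deviation)
- no earlier run changes the charge of scavenger; that part of a forecast is a guess
- a reading of starting complex is of its free form alone

- part of the starting complex that has reacted at the end, dawn
- part of the starting complex that has reacted at the end, midnight
- what raising the concentration of scavenger from its lowest to its highest value here does to the part of the starting complex that has reacted (changes below 5 percentage points count as none) (no change / it falls / it rises)

- Less incoming ligand than starting complex is charged. The ligand ratio, charged [incoming ligand] over charged [starting complex], is 0.500 in dawn and midnight. It is the ceiling on the reacted fraction, with the incoming ligand as limiting reagent.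
- Theta has a ratio of 0.750, yet it stood at 41.4% reacted after 80.0 min, below its ceiling. So the ratio gives a ceiling, not a time.
- A second number is needed. The second-order law through that theta reading, scaled to dawn's charges and 2.0 h, gives a progress number of 1.21. This reckoning then puts dawn at 41.2% reacted.
- The forecast is higher: 44% for dawn, 44% for midnight, and no change. On the scavenger it says: “I guess it is already in excess and has no effect.”

The flasks give:

- Dawn reaches 39.8% and midnight 39.6%, a change of −0.21 percentage points, so no change.

    complex with one exchanged + incoming ligand ⇌ leaving ligand + complex with two exchanged (K = 0.950, k = 0.00145 M⁻¹ s⁻¹)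
    leaving ligand + starting complex ⇌ idle adduct, settled at all times (K = 350 M⁻¹)
    scavenger + leaving ligand → scavenged by-product (k = 0.880 M⁻¹ s⁻¹)
    complex with one exchanged + capture agent → trapped intermediate (k = 0.00214 M⁻¹ s⁻¹)
    starting complex + incoming ligand ⇌ leaving ligand + complex with one exchanged (K = 11.0, k = 0.00509 M⁻¹ s⁻¹)

- With 0.019 M of scavenger, a neighbour of dawn reads 48.8%, more than dawn, with 11.0% as idle adduct.
- With 0.13 M of incoming ligand, the ratio is 2.06, and that neighbour of dawn reaches 93.2%.
- Dawn is not at rest at 2.0 h, with 17% of its incoming ligand left. After 20.0 h that share is 0%, and dawn has reacted 47.1%. Adding the 2.89% of complex with two exchanged, which took a second ligand, gives 50.0%, the ligand ratio of 50.0%.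
- Over the same time, complex with one exchanged falls from 20.8% to 0.174%, and trapped intermediate rises from 16.2% to 44.0%.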